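The ratio of JoTy made to KjTy made, which I called R, was what I wanted from the ochre flask, and the early share is R/(1+R).

| flask | Wy | Jo | Kj | remark | time |
|---|---|---|---|---|---|
| ochre | 26 mM | 33.8 mM | 65 mM | the very flask that is asked about, followed so far |  |
| flask | 26 mM | 33.8 mM | 65.0 mM |  | 2.5 h |

ochre run (percent of the Wy charged)

| time / min | JoTy / % | KjTy / % |
|---|---|---|
| 8.00 | 11.3 | 1.4 |
| 20.0 | 20.5 | 4.4 |
| 40.0 | 22.1 | 7.8 |
| 60.0 | 18.0 | 9.4 |

(scatter of a reading: 0.3 percentage points)

- share of JoTy in JoTy plus KjTy at 2.0 min
- share of JoTy in JoTy plus KjTy at 2.5 h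
- which of JoTy and KjTy there is more of at 2.5 h



I got R two ways. The first reading gave it directly, at 8.00 min, though that reading ignored any drain on JoTy and its small KjTy carried the full scatter of 0.3 percentage points. For the second, I let JoTy fall by first-order loss k and replaced its curve by its mean m, so that JoTy = R·KjTy − k·m·t. The mean was 11.8% up to 20.0 min and 17.7% up to 60.0 min, and those two readings gave k = 0.0462 min⁻¹.

| Way | R | Share |
|---|---|---|
| First reading | 8.07 | 89.0% |
| Balance | 7.13 | 87.7% |

The shares nearly agreed, but the R values parted. I put the KjTy reading at 40.0 min, which the balance had not used, into it and got 25.1% JoTy, more than the 22.1% read, but that JoTy reading had already gone into k, so this was no independent test. The gap was 3 points, and the scatter of 0.3 points on that KjTy reading enters the prediction multiplied by R, here 7.13, so the gap did not tell against the balance. I kept the first reading as a choice, since it stood nearer 2.0 min than the 20.0 min reading. Assuming R follows c(Jo)/c(Kj), I carried the selectivity factor σ = R·c(Kj)/c(Jo) = 15.5.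

The forecast gave 92% early, 28% late and KjTy ahead, judging that “KjTy levels off around 11–13%, assuming it is stable”.

    Jo + Ty → JoTy (k = 1.80 M⁻¹ s⁻¹)
    Kj + JoTy → KjJoTy (k = 0.0120 M⁻¹ s⁻¹)
    Wy → Ty (k = 3.80 × 10⁻⁴ s⁻¹)
    Ty → Ji (k = 0.00130 s⁻¹)
    Kj + Ty → KjTy (k = 0.110 M⁻¹ s⁻¹)

The flask gave 89.0% at 2.0 min and 27.3% at 2.5 h, with KjTy ahead, 12.7% against 4.77%; the two products had stood level at 1.61 h. On this flask, σ returned 89.0% for the early share. In the neighbour charged with 16 mM of Kj, everything else as in the recipe, σ gave R = 32.8 and a share of 97.0%. That neighbour gave 97.1% at 2.0 min, and at 2.5 h its share stood at 93.7%, with 48.3% JoTy.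

The readings are simulated from invented constants; the scatter is artificial.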